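I could not read G in cedar, alder or elm, for those runs report E, so I built my reckoning on the E readings and let G follow as the excess of E over a floor.

| flask | G | Q | X | remark | time | volume of the second phase over the first |
|---|---|---|---|---|---|---|
| cedar | 44 mM | 35.2 mM | 6.6 mM | run made earlier |  |  |
| alder | 44 mM | 35.2 mM | 9.9 mM | run made earlier |  |  |
| elm | 88 mM | 35.2 mM | 13.2 mM | run made earlier |  |  |
| flask | 44 mM | 35.2 mM | 13.2 mM |  | 12 h | 0.25 |

- cedar (time / h: E / %): 4.00: 25.8; 8.00: 21.8; 10.0: 20.7; 15.0: 19.4
- alder (time / h: E / %): 1.00: 39.6; 2.50: 29.4; 6.00: 22.7; 15.0: 17.4
- elm (time / h: E / %): 4.00: 1.4; 8.00: 0; 10.0: 0; 15.0: 0.4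

(standard deviation of a reading: 0.5 percentage points)

- in the second phase: Q; everything else is in the first
- charges count per volume of the first phase; a concentration in a rate is the amount of a species over the volume of its own phase; every rate counts per litre of the first phase
- the earlier runs hold the two phases in the same ratio of volumes as the flask asked about

1. how much E there is at 12 h, in percent of the G charged
2. the change that raises the amount of E at 12 h, in percent of the G charged most ("none" if none brings more than 2 percentage points) (Wednesday's / Thursday's / none)
3. amount of E at 12 h, in percent of the G charged, after Wednesday's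

I ran the flask slowly in my head. In the first instants Q crosses from its own phase and E climbs: alder already stood at 39.6% after 1.00 h, higher than its 29.4% at 2.50 h. In the middle E falls. Elm, with twice the G of cedar and twice its X, read 1.4% at 4.00 h, less than the 25.8% of cedar. X differs there as well, but I took G to destroy E, one for one.

Late on, if Q has stopped reacting, that picture makes one thing stand still. The floor, [E] minus [G] in percent of the G charged, stays put while both sink, and G dies away pseudo-first-order in E. X steps evenly from cedar (6.6 mM) through alder (9.9 mM) to the flask (13.2 mM), so I stepped the readings at 15.0 h, 19.4% and 17.4%, on once more. That gave the flask a floor of 15.4%, good to about 1.1 percentage points, if G was small by 15.0 h. I committed to E standing above it at 12 h by the G still there.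

The forecast gave 17.2%, 16.8% after Wednesday's, and Thursday's as the best change, on the ground that “Doubling Q removes the excess G, so E should rise greatly”. Against my floor, its 17.2% implies 1.8 points of G remaining.

The flask gave 17.4%, 17.6% after Wednesday's, and Thursday's as the best change, gaining 12 points against 0.15 points.

    Z ⇌ Q, rate k1*([Z] - [Q]/K1) per volume of the first phase (partition coefficient = 0.420, kL = 1.80 × 10⁻⁴ s⁻¹)
    G + Z → E (k = 0.0740 M⁻¹ s⁻¹)
    Z + E → L (k = 0.0240 M⁻¹ s⁻¹)
    G + E → J (k = 0.00640 M⁻¹ s⁻¹)
    Z + X → D (k = 0.0150 M⁻¹ s⁻¹)

The forecast's number would fail if Q were charged at 32.1 mM or 38.4 mM, where y has moved by 5 points. Taking the floor from 17.4% leaves 2 points as my reading of G, and the flask held 1.83%.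

The same flask stopped at 5.0 h, with Q at 0% and G at 7.27%, has E at floor plus G, 22.7%. The computed value is 22.9%.

The data were generated by integration from invented constants; scatter was added.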